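The route rests on closing ring C at its aryl ether bond, O1–C8a. Ring A enters as a C2v-symmetric 5-fluoro-2-methylresorcinol bis-MOM ether. Its fluorine lies para to the future C6 methyl and meta to the C5 and C7 oxygens. It first directs ortho-lithiation for acylation at C4a and then serves as nucleofuge at C8a, so the methyl can only end at C6. In the key step the C2 alkoxide of a 1-(2-fluoroaryl)-3-arylpropane-1,3-diol, its C2 centre set by asymmetric conjugate borylation of the 2'-fluorochalcone, displaces that fluoride without touching the stereocentre. Oxidation at C4, trans-selective enolate hydroxylation at C3 and MOM removal finish the synthesis.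

Key step: step 8

Remark: atom labels follow the chromanone numbering of the target (O1, C2, C3, C4, C4a, C5 to C8, C8a; ring B primed); geranyl means (2E)-3,7-dimethylocta-2,6-dien-1-yl and MOM means methoxymethyl.
Remark: 5-fluorobenzene-1,3-diol is taken as a commercial starting material; the C4 carbinol centre of 14, 15 and 16 is carried as a mixture of epimers and is destroyed in step 9.

Step 1
Reactants: 1 4-bromophenol; 2 geranyl bromide [(2E)-1-bromo-3,7-dimethylocta-2,6-diene]
Product: 3 4-bromo-2-geranylphenol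
Conditions: NaH (1.0 equiv), toluene, 0 °C; then 2, rt
Reagents that add atoms: none
Why: Phenolate C-allylation: sodium 4-bromophenoxide in a non-coordinating solvent reacts as a tight ion pair at carbon, so SN2 attack of the ortho carbon (para is blocked by bromine) on the primary allylic bromide should prevail over O-alkylation and leave the E-alkene untouched.

Step 2
Reactants: 3 4-bromo-2-geranylphenol
Product: 4 4-bromo-2-geranyl-1-(methoxymethoxy)benzene
Conditions: MOMCl, i-Pr2NEt, CH2Cl2, 0 °C to rt
Reagents that add atoms: chloromethyl methyl ether, COCCl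
Why: Williamson-type O-alkylation masks the phenol before the palladium and organolithium steps.

Step 3
Reactants: 4 4-bromo-2-geranyl-1-(methoxymethoxy)benzene; 5 N-methoxy-N-methylprop-2-enamide
Product: 6 (2E)-3-[3-geranyl-4-(methoxymethoxy)phenyl]-N-methoxy-N-methylprop-2-enamide
Conditions: Pd(OAc)2 (5 mol%), P(o-tol)3 (10 mol%), Et3N, DMF, 100 °C
Reagents that add atoms: none
Why: Mizoroki–Heck reaction: oxidative addition of the aryl bromide to zerovalent palladium, syn-insertion of the acrylamide and syn-β-hydride elimination should give the E-enamide, while the trisubstituted geranyl alkenes are too hindered to insert.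

Step 4
Reactants: 7 5-fluorobenzene-1,3-diol
Product: 8 1-fluoro-3,5-bis(methoxymethoxy)benzene
Conditions: MOMCl (2.5 equiv), i-Pr2NEt (3 equiv), CH2Cl2, 0 °C to rt
Reagents that add atoms: chloromethyl methyl ether, COCCl
Why: Double Williamson-type protection gives the symmetric bis-MOM ether whose oxygens later act as ortho-directing groups.

Step 5
Reactants: 8 1-fluoro-3,5-bis(methoxymethoxy)benzene
Product: 10 5-fluoro-1,3-bis(methoxymethoxy)-2-methylbenzene, via aryllithium 9 (not isolated)
Conditions: n-BuLi (1.1 equiv), THF, 0 °C; then MeI, 0 °C to rt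
Reagents that add atoms: iodomethane, CI; n-butyllithium, [Li]CCCC (lithium of intermediate 9 only)
Why: Directed ortho-metalation: coordination to the two flanking OMOM groups should guide n-BuLi to the position between them and not to the positions next to fluorine, and the aryllithium is then methylated by SN2 on iodomethane.

Step 6
Reactants: 10 5-fluoro-1,3-bis(methoxymethoxy)-2-methylbenzene; 6 (2E)-3-[3-geranyl-4-(methoxymethoxy)phenyl]-N-methoxy-N-methylprop-2-enamide
Product: 12 (2E)-1-[6-fluoro-2,4-bis(methoxymethoxy)-3-methylphenyl]-3-[3-geranyl-4-(methoxymethoxy)phenyl]prop-2-en-1-one, via aryllithium 11 (not isolated)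
Conditions: s-BuLi (1.1 equiv), THF, −78 °C; then 6, −78 °C; then H2O
Reagents that add atoms: sec-butyllithium, [Li]C(C)CC (lithium of intermediate 11 only)
Why: A second directed ortho-metalation can only occur at one of the two equivalent positions flanked by fluorine and OMOM, and Weinreb ketone synthesis (1,2-addition to the amide giving a chelated adduct that collapses only on work-up) should deliver the E-enone without over-addition.

Step 7
Reactants: 12 the 2'-fluorochalcone of step 6
Product: 15 (1RS,3S)-1-[6-fluoro-2,4-bis(methoxymethoxy)-3-methylphenyl]-3-[3-geranyl-4-(methoxymethoxy)phenyl]propane-1,3-diol, via β-boryl ketone 13 (not isolated), via γ-boryl alcohol 14 (not isolated)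
Conditions: CuCl (5 mol%), (R)-1-[(SP)-2-(diphenylphosphino)ferrocenyl]ethyldicyclohexylphosphine (5 mol%), NaOt-Bu (10 mol%), B2pin2 (1.1 equiv), MeOH (2 equiv), THF, rt; then NaBH4, 0 °C; then aqueous NaOH, H2O2, 0 °C
Reagents that add atoms: bis(pinacolato)diboron, CC1(C)OB(OC1(C)C)B1OC(C)(C)C(C)(C)O1 (boryl group of intermediates 13 and 14 only); hydrogen peroxide, OO (oxygen of the ring-B carbinol, the future O1)
Why: Copper-catalysed enantioselective conjugate borylation: the chiral bisphosphine copper boryl adds to the β-carbon of the enone under catalyst control (the ligand enantiomer used is the one that places boron on the face leading to 3S, its mirror image being equally available), NaBH4 then reduces the ketone without stereochemical demand, and alkaline peroxide converts C–B into C–O with retention.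

Step 8
Reactants: 15 the (1RS,3S)-1,3-diol of step 7
Product: 16 (2S,4RS)-2-[3-geranyl-4-(methoxymethoxy)phenyl]-5,7-bis(methoxymethoxy)-6-methyl-3,4-dihydro-2H-chromen-4-ol
Conditions: KOt-Bu (2.5 equiv), 18-crown-6 (2.5 equiv), THF, 60 °C; then H2O
Reagents that add atoms: none
Why: Both hydroxyl groups are deprotonated and the C2 alkoxide adds to the fluorine-bearing C8a, passing through a Meisenheimer-type anion (or its concerted equivalent) that expels fluoride, an addition–elimination nucleophilic aromatic substitution on a non-activated fluoroarene. The closest known reaction type is the base-mediated cyclisation of 3-(2-fluoroaryl)propan-1-ols to chromans, helped here by the inductive pull of the two meta OMOM groups at C5 and C7 and by the crown-ether-separated potassium alkoxide. Ring C is closed in the 6-exo mode onto the arene by the O1–C8a bond. No stereocentre is created: C2 keeps its S configuration because its C–O bond is never broken, and the C4 epimers converge in step 9. The step needs chemoselectivity between the two alkoxides and regioselectivity on ring A, and both are secured by the substrate, since the C4 alkoxide could only close a four-membered ring and fluorine, the sole nucleofuge, sits at C8a so that the methyl group ends at C6 and not at C8. The ring is closed at the alcohol oxidation level on purpose, because without a C4 carbonyl neither retro-aldol cleavage of the alkoxide nor E1cB opening of the product can erode C2.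

Step 9
Reactants: 16 the (2S,4RS)-chroman-4-ol of step 8
Product: 17 (2S)-2-[3-geranyl-4-(methoxymethoxy)phenyl]-5,7-bis(methoxymethoxy)-6-methyl-2,3-dihydro-4H-chromen-4-one
Conditions: Dess–Martin periodinane (1.3 equiv), CH2Cl2, 0 °C to rt
Reagents that add atoms: none
Why: Dess–Martin oxidation of the only free alcohol converges both C4 epimers on one ketone under near-neutral conditions that should leave the MOM ethers, the geranyl alkenes and the base-labile C2 centre untouched.

Step 10
Reactants: 17 the (2S)-chromanone of step 9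
Product: 19 (2R,3R)-3-hydroxy-2-[3-geranyl-4-(methoxymethoxy)phenyl]-5,7-bis(methoxymethoxy)-6-methyl-2,3-dihydro-4H-chromen-4-one, via sodium enolate 18 (not isolated)
Conditions: NaN(SiMe3)2 (1.1 equiv), THF, −78 °C; then 2-(phenylsulfonyl)-3-phenyloxaziridine (1.3 equiv), −78 °C; then AcOH, −78 °C
Reagents that add atoms: 2-(phenylsulfonyl)-3-phenyloxaziridine, O=S(=O)(N1OC1c1ccccc1)c1ccccc1; sodium bis(trimethylsilyl)amide, C[Si](C)(C)N([Na])[Si](C)(C)C (sodium of intermediate 18 only)
Why: Davis enolate hydroxylation: the enolate, formed at −78 °C where E1cB opening of the pyranone ring is slow, should be attacked at C3 by the electrophilic oxaziridine oxygen on the face opposite the C2 aryl group, giving the 2,3-trans (2R,3R) ketol, while the isolated geranyl alkenes do not react with the oxaziridine at this temperature.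

Step 11
Reactants: 19 the tris-MOM-protected (2R,3R)-ketol of step 10
Product: 20 (2R,3R)-2-[3-geranyl-4-hydroxyphenyl]-3,5,7-trihydroxy-6-methyl-2,3-dihydro-4H-chromen-4-one (target)
Conditions: 3 M aqueous HCl, MeOH, 45 °C
Reagents that add atoms: none
Why: Acid-catalysed acetal exchange with methanol removes the three aryl MOM ethers under conditions mild enough that the ortho-geranyl phenol should not cyclise to a chroman and the trans ketol should not epimerise.

Compound list
1 | 4-bromophenol | Oc1ccc(Br)cc1 | starting material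
2 | geranyl bromide, (2E)-1-bromo-3,7-dimethylocta-2,6-diene | BrC/C=C(\C)CCC=C(C)C | starting material
3 | 4-bromo-2-[(2E)-3,7-dimethylocta-2,6-dien-1-yl]phenol | Oc1ccc(Br)cc1C/C=C(\C)CCC=C(C)C | intermediate
4 | 4-bromo-2-[(2E)-3,7-dimethylocta-2,6-dien-1-yl]-1-(methoxymethoxy)benzene | COCOc1ccc(Br)cc1C/C=C(\C)CCC=C(C)C | intermediate
5 | N-methoxy-N-methylprop-2-enamide | C=CC(=O)N(C)OC | starting material
6 | (2E)-3-{3-[(2E)-3,7-dimethylocta-2,6-dien-1-yl]-4-(methoxymethoxy)phenyl}-N-methoxy-N-methylprop-2-enamide | CON(C)C(=O)/C=C/c1ccc(OCOC)c(C/C=C(\C)CCC=C(C)C)c1 | intermediate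
7 | 5-fluorobenzene-1,3-diol | Oc1cc(O)cc(F)c1 | starting material
8 | 1-fluoro-3,5-bis(methoxymethoxy)benzene | COCOc1cc(F)cc(OCOC)c1 | intermediate
9 | [4-fluoro-2,6-bis(methoxymethoxy)phenyl]lithium | [Li]c1c(OCOC)cc(F)cc1OCOC | intermediate (not isolated)
10 | 5-fluoro-1,3-bis(methoxymethoxy)-2-methylbenzene | COCOc1cc(F)cc(OCOC)c1C | intermediate
11 | [6-fluoro-2,4-bis(methoxymethoxy)-3-methylphenyl]lithium | [Li]c1c(F)cc(OCOC)c(C)c1OCOC | intermediate (not isolated)
12 | (2E)-1-[6-fluoro-2,4-bis(methoxymethoxy)-3-methylphenyl]-3-{3-[(2E)-3,7-dimethylocta-2,6-dien-1-yl]-4-(methoxymethoxy)phenyl}prop-2-en-1-one | COCOc1cc(F)c(C(=O)/C=C/c2ccc(OCOC)c(C/C=C(\C)CCC=C(C)C)c2)c(OCOC)c1C | intermediate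
13 | (3S)-1-[6-fluoro-2,4-bis(methoxymethoxy)-3-methylphenyl]-3-{3-[(2E)-3,7-dimethylocta-2,6-dien-1-yl]-4-(methoxymethoxy)phenyl}-3-(4,4,5,5-tetramethyl-1,3,2-dioxaborolan-2-yl)propan-1-one | COCOc1cc(F)c(C(=O)C[C@H](B2OC(C)(C)C(C)(C)O2)c2ccc(OCOC)c(C/C=C(\C)CCC=C(C)C)c2)c(OCOC)c1C | intermediate (not isolated)
14 | (1RS,3S)-1-[6-fluoro-2,4-bis(methoxymethoxy)-3-methylphenyl]-3-{3-[(2E)-3,7-dimethylocta-2,6-dien-1-yl]-4-(methoxymethoxy)phenyl}-3-(4,4,5,5-tetramethyl-1,3,2-dioxaborolan-2-yl)propan-1-ol | COCOc1cc(F)c(C(O)C[C@H](B2OC(C)(C)C(C)(C)O2)c2ccc(OCOC)c(C/C=C(\C)CCC=C(C)C)c2)c(OCOC)c1C | intermediate (not isolated)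
15 | (1RS,3S)-1-[6-fluoro-2,4-bis(methoxymethoxy)-3-methylphenyl]-3-{3-[(2E)-3,7-dimethylocta-2,6-dien-1-yl]-4-(methoxymethoxy)phenyl}propane-1,3-diol | COCOc1cc(F)c(C(O)C[C@H](O)c2ccc(OCOC)c(C/C=C(\C)CCC=C(C)C)c2)c(OCOC)c1C | intermediate
16 | (2S,4RS)-2-{3-[(2E)-3,7-dimethylocta-2,6-dien-1-yl]-4-(methoxymethoxy)phenyl}-5,7-bis(methoxymethoxy)-6-methyl-3,4-dihydro-2H-chromen-4-ol | COCOc1cc2O[C@H](c3ccc(OCOC)c(C/C=C(\C)CCC=C(C)C)c3)CC(O)c2c(OCOC)c1C | intermediate
17 | (2S)-2-{3-[(2E)-3,7-dimethylocta-2,6-dien-1-yl]-4-(methoxymethoxy)phenyl}-5,7-bis(methoxymethoxy)-6-methyl-2,3-dihydro-4H-chromen-4-one | COCOc1cc2O[C@H](c3ccc(OCOC)c(C/C=C(\C)CCC=C(C)C)c3)CC(=O)c2c(OCOC)c1C | intermediate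
18 | sodium (2S)-2-{3-[(2E)-3,7-dimethylocta-2,6-dien-1-yl]-4-(methoxymethoxy)phenyl}-5,7-bis(methoxymethoxy)-6-methyl-2H-chromen-4-olate | COCOc1cc2O[C@H](c3ccc(OCOC)c(C/C=C(\C)CCC=C(C)C)c3)C=C(O[Na])c2c(OCOC)c1C | intermediate (not isolated)
19 | (2R,3R)-2-{3-[(2E)-3,7-dimethylocta-2,6-dien-1-yl]-4-(methoxymethoxy)phenyl}-3-hydroxy-5,7-bis(methoxymethoxy)-6-methyl-2,3-dihydro-4H-chromen-4-one | COCOc1cc2O[C@H](c3ccc(OCOC)c(C/C=C(\C)CCC=C(C)C)c3)[C@@H](O)C(=O)c2c(OCOC)c1C | intermediate
20 | (2R,3R)-2-{3-[(2E)-3,7-dimethylocta-2,6-dien-1-yl]-4-hydroxyphenyl}-3,5,7-trihydroxy-6-methyl-2,3-dihydro-4H-chromen-4-one | Oc1cc2O[C@H](c3ccc(O)c(C/C=C(\C)CCC=C(C)C)c3)[C@@H](O)C(=O)c2c(O)c1C | target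

Total steps: 11. Longest linear sequence: 9 steps (steps 1, 2, 3, 6, 7, 8, 9, 10, 11).

Steps most likely to fail

Step 8. The non-activated C–F bond may be displaced too slowly at 60 °C, and forcing the temperature invites base-mediated migration of the benzylic-allylic double bond of the geranyl group into conjugation with ring B. The fallback restores carbonyl activation and sets out from chalcone 12. The conjugate borylation of step 7 is run as before, but boronate 13 is oxidised directly with NaBO3·4H2O in THF/H2O, without NaBH4, to give (3S)-1-[6-fluoro-2,4-bis(methoxymethoxy)-3-methylphenyl]-3-hydroxy-3-[3-geranyl-4-(methoxymethoxy)phenyl]propan-1-one F1. With the ketone ortho to fluorine, F1 should cyclise by carbonyl-activated nucleophilic aromatic substitution with Cs2CO3 in MeCN at rt. This gives chromanone 17 directly, so the route is rejoined at 17 and step 9 is not needed. The price is the retro-aldol and enolisation chemistry of the ketone, which is why this closure is the second choice. It should be run cold and stopped at full conversion.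

Step 10. The enolate may open the pyranone ring by E1cB expulsion of the C8a phenoxide, which would scramble C2, or may add to the sulfonimine formed from the oxaziridine. The fallback avoids a free enolate and sets out from 17. Deprotonation with LiN(i-Pr)2 in the presence of Me3SiCl (in situ quench, THF, −78 °C) should give (2S)-2-[3-geranyl-4-(methoxymethoxy)phenyl]-5,7-bis(methoxymethoxy)-6-methyl-4-(trimethylsilyloxy)-2H-chromene F2. The neutral enol ether is oxidised with the same N-sulfonyloxaziridine in CHCl3 at 40 °C, anti to the C2 aryl group, to give after silyl migration (2R,3R)-2-[3-geranyl-4-(methoxymethoxy)phenyl]-5,7-bis(methoxymethoxy)-6-methyl-3-(trimethylsilyloxy)-2,3-dihydro-4H-chromen-4-one F3. Brief treatment with dilute aqueous HCl in THF removes the silyl group and returns to the route at 19.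

Step 6. The hindered ortho-fluoroaryllithium 11 may add too slowly to the amide at −78 °C, and on warming it loses lithium fluoride to an aryne. The fallback uses a faster electrophile and sets out from 6 and 10. Reduction of 6 with i-Bu2AlH (THF, −78 °C) should give (2E)-3-[3-geranyl-4-(methoxymethoxy)phenyl]prop-2-enal F4. Aryllithium 11, made from 10 as in step 6, adds to F4 at −78 °C to give racemic (2E)-1-[6-fluoro-2,4-bis(methoxymethoxy)-3-methylphenyl]-3-[3-geranyl-4-(methoxymethoxy)phenyl]prop-2-en-1-ol F5. Oxidation of F5 with MnO2 in CH2Cl2 returns to the route at chalcone 12.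

Further compounds
F1 | step 8 | (3S)-1-[6-fluoro-2,4-bis(methoxymethoxy)-3-methylphenyl]-3-hydroxy-3-{3-[(2E)-3,7-dimethylocta-2,6-dien-1-yl]-4-(methoxymethoxy)phenyl}propan-1-one | COCOc1cc(F)c(C(=O)C[C@H](O)c2ccc(OCOC)c(C/C=C(\C)CCC=C(C)C)c2)c(OCOC)c1C
F2 | step 10 | (2S)-2-{3-[(2E)-3,7-dimethylocta-2,6-dien-1-yl]-4-(methoxymethoxy)phenyl}-5,7-bis(methoxymethoxy)-6-methyl-4-(trimethylsilyloxy)-2H-chromene | COCOc1cc2O[C@H](c3ccc(OCOC)c(C/C=C(\C)CCC=C(C)C)c3)C=C(O[Si](C)(C)C)c2c(OCOC)c1C
F3 | step 10 | (2R,3R)-2-{3-[(2E)-3,7-dimethylocta-2,6-dien-1-yl]-4-(methoxymethoxy)phenyl}-5,7-bis(methoxymethoxy)-6-methyl-3-(trimethylsilyloxy)-2,3-dihydro-4H-chromen-4-one | COCOc1cc2O[C@H](c3ccc(OCOC)c(C/C=C(\C)CCC=C(C)C)c3)[C@@H](O[Si](C)(C)C)C(=O)c2c(OCOC)c1C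
F4 | step 6 | (2E)-3-{3-[(2E)-3,7-dimethylocta-2,6-dien-1-yl]-4-(methoxymethoxy)phenyl}prop-2-enal | O=C/C=C/c1ccc(OCOC)c(C/C=C(\C)CCC=C(C)C)c1
F5 | step 6 | (2E)-1-[6-fluoro-2,4-bis(methoxymethoxy)-3-methylphenyl]-3-{3-[(2E)-3,7-dimethylocta-2,6-dien-1-yl]-4-(methoxymethoxy)phenyl}prop-2-en-1-ol (racemic) | COCOc1cc(F)c(C(O)/C=C/c2ccc(OCOC)c(C/C=C(\C)CCC=C(C)C)c2)c(OCOC)c1C
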